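**Retrosynthetic overview**

1. Numbering (hydroazulene numbers of the target, used for the same atoms in all intermediates): cyclopentane C1–C2–C3(iPr)–C3a(OH)–C8a(Me); cycloheptane C3a–C4–C5–C6(Me,OH)–C7(OCOAr)–C8–C8a.
2. End game: ester 14 ⇐ triol 12 (acylation of the only secondary hydroxyl, C7) ⇐ epoxide 11 (water opens C6 with inversion) ⇐ alkenol 10 (C6=C7 alkene, epoxidation directed by the C3a hydroxyl).
3. Key disconnection: bicyclic dienol 9 ⇐ monocyclic oxolane 7. A Claisen shift (C8–C8a formed, C6–O broken) expands the five-membered oxolane (O, C3a, C4, C5, C6) to the seven-membered carbocycle with a C3a ketone, and a carbonyl-ene reaction then closes the cyclopentane (C3–C3a) in the same flask.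
4. Enabling feature: the two tertiary carbinol carbons C3a and C6 of the seven-membered ring are 1,4-related through the C4–C5 bridge, so one oxygen ties them into an oxolane in which C7=C8 is a vinyl group on C6 and the quaternary C8a is the alkylidene carbon on C3a (C6=C7 lies γ,δ to a C3a carbonyl); C3a(OH)–C3(isopropyl) is the retron of the ene closure.
5. Oxolane 7 ⇐ (R)-linalool 1 (C3a to C8, the C6 methyl, the later C3a oxygen, the only stereocentre) + homoprenyl bromide 4 (C1 to C3 and the isopropyl carbons), joined through alkynol 5; anti iodocyclisation and methyl cross-coupling fix the enol-ether geometry. Ring order: oxolane (temporary) → seven-membered ring → five-membered ring.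

Key step: step 6

Remark on the chemistry: (R)-(−)-linalool of high enantiomeric purity is assumed, because its stereocentre (the later C6) is the sole source of absolute configuration.

**Route**

Step 1
Reactants: 1 (R)-(−)-linalool, (3R)-3,7-dimethylocta-1,6-dien-3-ol
Product: 2 (5R)-5-ethenyl-5-methyloxolan-2-ol (lactol, both C2 epimers)
Conditions: O3, CH2Cl2/MeOH, −78 °C (Sudan red 7B as end-point indicator); then Me2S, −78 °C → rt
Reagents that add atoms: ozone, [O-][O+]=O
Why: Chemoselective ozonolysis with reductive work-up: ozone cleaves the electron-rich trisubstituted alkene much faster than the vinyl group next to the carbinol, and the released γ-hydroxy aldehyde closes to the lactol without touching the stereocentre.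

Step 2
Reactants: 2 (5R)-5-ethenyl-5-methyloxolan-2-ol
Product: 3 (3R)-3-methylhept-1-en-6-yn-3-ol
Conditions: dimethyl (1-diazo-2-oxopropyl)phosphonate, K2CO3, MeOH, 0 °C → rt
Reagents that add atoms: dimethyl (1-diazo-2-oxopropyl)phosphonate, COP(=O)(OC)C(=[N+]=[N-])C(C)=O
Why: Seyferth–Gilbert homologation with the Ohira–Bestmann reagent converts the open hydroxy-aldehyde form of the lactol into the terminal alkyne under mild carbonate conditions that the tertiary allylic alcohol tolerates.

Step 3
Reactants: 3 (3R)-3-methylhept-1-en-6-yn-3-ol; 4 5-bromo-2-methylpent-2-ene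
Product: 5 (3R)-3,11-dimethyldodeca-1,10-dien-6-yn-3-ol
Conditions: n-BuLi (2.1 equiv), THF, −78 → 0 °C; then 4, DMPU, 0 °C → rt
Reagents that add atoms: none
Why: SN2 alkylation of a lithium acetylide: in the alkoxide–acetylide dianion the acetylide carbon is much the better nucleophile toward the primary bromide than the hindered tertiary alkoxide.

Step 4
Reactants: 5 (3R)-3,11-dimethyldodeca-1,10-dien-6-yn-3-ol
Product: 6 (2E,5R)-5-ethenyl-2-(1-iodo-5-methylhex-4-en-1-ylidene)-5-methyloxolane
Conditions: NIS, NaHCO3, MeCN, −20 → 0 °C, dark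
Reagents that add atoms: N-iodosuccinimide, O=C1CCC(=O)N1I
Why: Electrophilic iodocyclisation of a 4-alkyn-1-ol: 5-exo-dig anti addition of the tertiary hydroxyl and iodine across the alkyne should set the E geometry (iodine trans to the ring oxygen, chain cis), whereas an iodonium ion at the distant alkene has no nucleophile in reach and reverts.

Step 5
Reactants: 6 (2E,5R)-5-ethenyl-2-(1-iodo-5-methylhex-4-en-1-ylidene)-5-methyloxolane
Product: 7 (2Z,5R)-5-ethenyl-5-methyl-2-(6-methylhept-5-en-2-ylidene)oxolane
Conditions: MeZnCl (2 equiv), Pd(PPh3)4 (5 mol %), THF, 0 °C → rt; chromatography on Et3N-deactivated support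
Reagents that add atoms: methylzinc chloride, C[Zn]Cl
Why: Negishi cross-coupling of the alkenyl iodide proceeds with retention of double-bond geometry, so methyl enters trans to the ring oxygen and the tetrasubstituted enol ether should form as the single Z isomer.

Step 6
Reactants: 7 (2Z,5R)-5-ethenyl-5-methyl-2-(6-methylhept-5-en-2-ylidene)oxolane
Product: 9 (3R,3aS,8aR)-6,8a-dimethyl-3-(prop-1-en-2-yl)-2,3,4,5,8,8a-hexahydro-1H-azulen-3a-ol, via cycloheptenone 8 (not isolated)
Conditions: PhMe, 150 °C, base-washed sealed tube; then cool to −78 °C, CH2Cl2, Me2AlCl (1.5 equiv), −78 → −20 °C; aq. potassium sodium tartrate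
Reagents that add atoms: none
Why: Heating 7 effects a concerted [3,3]-sigmatropic (Claisen) shift in which the vinyl terminus C8 bonds to the alkylidene carbon C8a as the ring C6–O bond breaks, so the five-membered oxolane (O, C3a, C4, C5, C6) is expanded by two atoms into the seven-membered carbocycle of 8 (C3a, C4, C5, C6, C7, C8, C8a) with the oxygen expelled from the ring as the C3a carbonyl; the closest known reaction type is the Claisen ring expansion of 2-alkylidene-5-vinyltetrahydrofurans to cyclohept-4-enones, which is known for fully substituted alkylidene carbons as well. The seven-membered ring thus closes inside a bridged six-centre transition state (oxygen bridging C3a and C6) in which the vinyl group can reach only the enol-ether face on which it stands at C6, so the R configuration of C6 and the Z geometry (chain cis to oxygen, methyl trans) are translated into the R quaternary centre C8a while C6 becomes sp2. Me2AlCl then complexes the C3a ketone and a carbonyl-ene reaction closes the cyclopentane by C3–C3a bond formation (5-exo attack of the less substituted carbon of the trisubstituted alkene on the carbonyl, tether anchored at the α-carbon C8a) with transfer of an allylic methyl hydrogen to oxygen, which leaves the isopropenyl group and releases methane from aluminium. The three-carbon tether on C8a can reach only the carbonyl face that places the new C3–C3a bond cis to C8a–C1, because the other face would demand a torsion of more than 120° about C8a–C3a in the cycloheptanone, so the C3a hydroxyl should end up cis to the angular methyl. The six-centre ene transition state requires the isopropylidene unit to lie syn to the carbonyl oxygen for the hydrogen shift, so the isopropenyl group at C3 should end up cis to the hydroxyl, which is the all-cis array of C3, C3a and C8a in the target. The step needs the sigmatropic shift to outrun proton-catalysed migration of the enol-ether double bond into the ring (base-washed glass, no acid until the ketone has formed) and needs the Lewis acid to ignore the C6=C7 alkene, which is secured because that alkene could bond to C3a only through a four-membered ring.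

Step 7
Reactants: 9 (3R,3aS,8aR)-6,8a-dimethyl-3-(prop-1-en-2-yl)-2,3,4,5,8,8a-hexahydro-1H-azulen-3a-ol
Product: 10 (3R,3aS,8aR)-6,8a-dimethyl-3-(propan-2-yl)-2,3,4,5,8,8a-hexahydro-1H-azulen-3a-ol
Conditions: H2 (1 atm), RhCl(PPh3)3 (5 mol %), benzene/EtOH, rt
Reagents that add atoms: none
Why: Homogeneous hydrogenation with RhCl(PPh3)3 saturates the 1,1-disubstituted isopropenyl group and leaves the trisubstituted ring alkene untouched (substitution-controlled chemoselectivity); no stereocentre is created.

Step 8
Reactants: 10 (3R,3aS,8aR)-6,8a-dimethyl-3-(propan-2-yl)-2,3,4,5,8,8a-hexahydro-1H-azulen-3a-ol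
Product: 11 (3R,3aS,6S,7R,8aR)-6,7-epoxy-6,8a-dimethyl-3-(propan-2-yl)decahydroazulen-3a-ol (epoxide oxygen on the face of the C3a hydroxyl and C8a methyl)
Conditions: VO(acac)2 (5 mol %), t-BuOOH (1.5 equiv, decane solution), CH2Cl2, 0 °C → rt
Reagents that add atoms: tert-butyl hydroperoxide, CC(C)(C)OO
Why: Hydroxyl-directed epoxidation with VO(acac)2/t-BuOOH: the vanadium alkoxide of the bishomoallylic C3a hydroxyl should deliver oxygen across the ring to the alkene face syn to that hydroxyl, and an epoxide on this face cannot be attacked from behind by the same hydroxyl.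

Step 9
Reactants: 11 (3R,3aS,6S,7R,8aR)-6,7-epoxy-6,8a-dimethyl-3-(propan-2-yl)decahydroazulen-3a-ol
Product: 12 (3R,3aS,6R,7R,8aR)-6,8a-dimethyl-3-(propan-2-yl)decahydroazulene-3a,6,7-triol
Conditions: HClO4 (0.05 M aq., cat.), THF/H2O, 0 °C
Reagents that add atoms: water, O
Why: Acid-catalysed epoxide hydrolysis: water opens the protonated epoxide at the tertiary carbon C6 with inversion (anti opening), which places the C6 hydroxyl anti and leaves the C7 oxygen syn to the C3a hydroxyl, i.e. the trans-6,7-diol of the target.

Step 10
Reactants: 12 (3R,3aS,6R,7R,8aR)-6,8a-dimethyl-3-(propan-2-yl)decahydroazulene-3a,6,7-triol; 13 4-methoxybenzoyl chloride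
Product: 14 (3R,3aS,6R,7R,8aR)-3a,6-dihydroxy-6,8a-dimethyl-3-(propan-2-yl)decahydroazulen-7-yl 4-methoxybenzoate (target)
Conditions: 13 (1.2 equiv), DMAP (0.2 equiv), pyridine, CH2Cl2, 0 °C → rt
Reagents that add atoms: none
Why: DMAP-catalysed acylation (nucleophilic catalysis) esterifies the only secondary hydroxyl, the two tertiary alcohols being inert under these conditions; no stereocentre is affected.

**Compound list**

1 | (R)-(−)-linalool, (3R)-3,7-dimethylocta-1,6-dien-3-ol | CC(C)=CCC[C@@](C)(O)C=C | starting material
2 | (5R)-5-ethenyl-5-methyloxolan-2-ol (both C2 epimers) | OC1CC[C@](C)(C=C)O1 | intermediate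
3 | (3R)-3-methylhept-1-en-6-yn-3-ol | C#CCC[C@@](C)(O)C=C | intermediate
4 | 5-bromo-2-methylpent-2-ene | CC(C)=CCCBr | starting material
5 | (3R)-3,11-dimethyldodeca-1,10-dien-6-yn-3-ol | CC(C)=CCCC#CCC[C@@](C)(O)C=C | intermediate
6 | (2E,5R)-5-ethenyl-2-(1-iodo-5-methylhex-4-en-1-ylidene)-5-methyloxolane | CC(C)=CCC/C(I)=C1/CC[C@](C)(C=C)O1 | intermediate
7 | (2Z,5R)-5-ethenyl-5-methyl-2-(6-methylhept-5-en-2-ylidene)oxolane | CC(C)=CCC/C(C)=C1/CC[C@](C)(C=C)O1 | intermediate
8 | (2R)-2,5-dimethyl-2-(4-methylpent-3-en-1-yl)cyclohept-4-en-1-one | CC1=CC[C@@](C)(CCC=C(C)C)C(=O)CC1 | intermediate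
9 | (3R,3aS,8aR)-6,8a-dimethyl-3-(prop-1-en-2-yl)-2,3,4,5,8,8a-hexahydro-1H-azulen-3a-ol | CC1=CC[C@@]2(C)CC[C@H](C(C)=C)[C@@]2(O)CC1 | intermediate
10 | (3R,3aS,8aR)-6,8a-dimethyl-3-(propan-2-yl)-2,3,4,5,8,8a-hexahydro-1H-azulen-3a-ol | CC1=CC[C@@]2(C)CC[C@H](C(C)C)[C@@]2(O)CC1 | intermediate
11 | (3R,3aS,6S,7R,8aR)-6,7-epoxy-6,8a-dimethyl-3-(propan-2-yl)decahydroazulen-3a-ol | O1[C@@H]2C[C@@]3(C)CC[C@H](C(C)C)[C@@]3(O)CC[C@]12C | intermediate
12 | (3R,3aS,6R,7R,8aR)-6,8a-dimethyl-3-(propan-2-yl)decahydroazulene-3a,6,7-triol | O[C@@H]1C[C@@]2(C)CC[C@H](C(C)C)[C@@]2(O)CC[C@@]1(C)O | intermediate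
13 | 4-methoxybenzoyl chloride | COc1ccc(cc1)C(Cl)=O | starting material
14 | (3R,3aS,6R,7R,8aR)-3a,6-dihydroxy-6,8a-dimethyl-3-(propan-2-yl)decahydroazulen-7-yl 4-methoxybenzoate | COc1ccc(C(=O)O[C@@H]2C[C@@]3(C)CC[C@H](C(C)C)[C@@]3(O)CC[C@@]2(C)O)cc1 | target

**Step count and risks**

Total step count: 10. Longest linear sequence: 10 steps (1 → 14).

Most likely to fail, step 6. Traces of acid at 150 °C may move the exocyclic enol-ether double bond into the ring before the sigmatropic shift, which takes the substrate out of the [3,3] manifold. In the second stage, chloride capture of the cyclising cation or a stepwise closure may erode the cis relation at C3. Fallback: from 7 the ring expansion is run with i-Bu3Al (CH2Cl2, −78 → 0 °C). This aluminium-promoted Claisen ring expansion proceeds far below the temperature of double-bond migration and reduces the new ketone in the flask to (2R)-2,5-dimethyl-2-(4-methylpent-3-en-1-yl)cyclohept-4-en-1-ol F6 (both carbinol epimers). Dess–Martin oxidation then returns ketone 8, now isolated and purified, which is cyclised separately with Me2AlCl to 9.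

Second, step 4. Reversible iodonium formation at the remote trisubstituted alkene may become productive, or 6-endo closure may compete with the 5-exo mode. Fallback: the trisubstituted alkene is introduced only after halocyclisation and ring expansion.
- From 3 the dianion is alkylated with 2-(2-bromoethyl)-1,3-dioxolane to (3R)-9-(1,3-dioxolan-2-yl)-3-methylnon-1-en-6-yn-3-ol F1.
- Iodocyclisation with NIS should give (2E,5R)-2-[3-(1,3-dioxolan-2-yl)-1-iodopropylidene]-5-ethenyl-5-methyloxolane F2.
- Negishi methylation should give (2Z,5R)-2-[4-(1,3-dioxolan-2-yl)butan-2-ylidene]-5-ethenyl-5-methyloxolane F3.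
- The thermal Claisen ring expansion (PhMe, 150 °C) should give (2R)-2-[2-(1,3-dioxolan-2-yl)ethyl]-2,5-dimethylcyclohept-4-en-1-one F4.
- Acetal hydrolysis (PPTS, wet acetone) gives 3-[(1R)-1,4-dimethyl-7-oxocyclohept-3-en-1-yl]propanal F5.
- An aldehyde-selective Wittig reaction with isopropylidenetriphenylphosphorane returns ketone 8, which is cyclised with Me2AlCl to 9 as in step 6.

Third, step 8. The tertiary hydroxyl may fail to direct the oxidant, giving poor facial selectivity, and an epoxide on the far face could be opened across the ring by the C3a hydroxyl; the acid of step 9 could also dehydrate the C3a alcohol. Fallback: from 10, dihydroxylation with OsO4 (cat.)/NMO from the less hindered face, anti to the angular methyl and hydroxyl, should give the cis-diol (3R,3aS,6R,7S,8aR)-6,8a-dimethyl-3-(propan-2-yl)decahydroazulene-3a,6,7-triol F7. Mitsunobu esterification of its secondary hydroxyl with 4-methoxybenzoic acid (PPh3, DIAD, THF) inverts C7 and leads directly to 14.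

**Further compounds**

F1 | step 4 | (3R)-9-(1,3-dioxolan-2-yl)-3-methylnon-1-en-6-yn-3-ol | O1CCOC1CCC#CCC[C@@](C)(O)C=C
F2 | step 4 | (2E,5R)-2-[3-(1,3-dioxolan-2-yl)-1-iodopropylidene]-5-ethenyl-5-methyloxolane | O1CCOC1CC/C(I)=C2/CC[C@](C)(C=C)O2
F3 | step 4 | (2Z,5R)-2-[4-(1,3-dioxolan-2-yl)butan-2-ylidene]-5-ethenyl-5-methyloxolane | O1CCOC1CC/C(C)=C2/CC[C@](C)(C=C)O2
F4 | step 4 | (2R)-2-[2-(1,3-dioxolan-2-yl)ethyl]-2,5-dimethylcyclohept-4-en-1-one | CC1=CC[C@@](C)(CCC2OCCO2)C(=O)CC1
F5 | step 4 | 3-[(1R)-1,4-dimethyl-7-oxocyclohept-3-en-1-yl]propanal | CC1=CC[C@@](C)(CCC=O)C(=O)CC1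
F6 | step 6 | (2R)-2,5-dimethyl-2-(4-methylpent-3-en-1-yl)cyclohept-4-en-1-ol | CC1=CC[C@@](C)(CCC=C(C)C)C(O)CC1
F7 | step 8 | (3R,3aS,6R,7S,8aR)-6,8a-dimethyl-3-(propan-2-yl)decahydroazulene-3a,6,7-triol | O[C@H]1C[C@@]2(C)CC[C@H](C(C)C)[C@@]2(O)CC[C@@]1(C)O
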